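**Retrosynthetic overview**

1. Numbering: the right half is numbered as a drimane (ring A = C1–C5 and C10, ring B = C5–C10, linker C11–C12), the left half as a 1-benzoxepine. The last C–C bond is C9–C11, made by B-alkyl Suzuki coupling of a ring B 6,8-dien-9-yl triflate with the left-half vinyl ketone. The diene comes from the 8-methyl-7-en-9-one, and ring B is closed by aldol condensation (C7=C8).
2. Ring A, with C3, C5 and C10, comes from one [3+3] operation that forms C2–C3 and C5–C10. Reductive opening of 1-methylcyclopropyl ethyl ketone gives a 1,3-bis-nucleophile (C2 carbanion, C10 enolate), which adds to an aldehyde/enethioate bis-electrophile (Barbier addition, then 6-exo Michael closure).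
3. Enabling feature: in ring A, C10 (quaternary, methyl-bearing, next to C9, which stays a carbonyl until the coupling) and C2 are 1,3-related through the unfunctionalised C1, so C10–C1–C2 can be carried as a cyclopropane. C3 (carbinol) and C5 are 1,3-related through the gem-dimethyl C4, which makes the C3 aldehyde non-enolisable and insulates it from the C5=C6–C7 acceptor.
4. Left half: oxepane and cyclohexane are formed together by a Lewis acid cascade of the (6S,7S,10S)-bis-epoxide of farnesyl acetate. Hydrogenation sets the axial C7 methyl; oxidation and methylenation give the vinyl ketone.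
5. Ring order: ring A (step 4), ring B (step 7); oxepane and left cyclohexane (step 11); union (step 16); deprotection (step 17).

Key step: step 4

Remarks on the chemistry (assumptions):
- Step 4 gives 9 as a racemate of one relative configuration; the SMILES shows the enantiomer carried on after the resolution in step 5.
- Compound 3 is sold as its dimer and is used after cracking to the monomer.
- The L-fructose-derived Shi ketone (enantiomer of the common catalyst) is taken as available.
- Step 11 may give some endocyclic alkene isomer beside 18; it gives the same product in step 12.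

**Route**

Step 1
Reactants: 1 1-methylcyclopropane-1-carboxylic acid
Product: 2 1-(1-methylcyclopropyl)propan-1-one
Conditions: EtLi (2.2 equiv), Et2O, 0 °C to rt; inverse quench into cold 1 M HCl
Reagents that add atoms: ethyllithium, [Li]CC
Why: Addition of an organolithium to the lithium carboxylate stops at the gem-dialkoxide, which gives the ketone on aqueous work-up (carboxylic acid to ketone with two equivalents of RLi); no stereocenter is formed.

Step 2
Reactants: 3 3-hydroxy-2,2-dimethylpropanal
Product: 5 S-ethyl (2E)-5-hydroxy-4,4-dimethylpent-2-enethioate, via thioester ylide 4 (not isolated)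
Conditions: Ph3P=C=C=O, EtSH, THF, rt, 1 h; then 3, toluene, 80 °C
Reagents that add atoms: (triphenylphosphoranylidene)ketene, O=C=C=P(c1ccccc1)(c1ccccc1)c1ccccc1; ethanethiol, CCS
Why: Three-component Wittig olefination in which ethanethiol adds to the ketenylidene phosphorane to give the stabilised ylide 4, which olefinates the α-quaternary aldehyde E-selectively; forming 4 first keeps the free hydroxyl of 3 out of the addition.

Step 3
Reactants: 5 S-ethyl (2E)-5-hydroxy-4,4-dimethylpent-2-enethioate
Product: 6 S-ethyl (2E)-4,4-dimethyl-5-oxopent-2-enethioate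
Conditions: Dess–Martin periodinane, NaHCO3, CH2Cl2, 0 °C to rt
Reagents that add atoms: none
Why: Dess–Martin oxidation of the neopentyl primary alcohol gives the non-enolisable aldehyde without touching the thioester or the E-alkene.

Step 4
Reactants: 2 1-(1-methylcyclopropyl)propan-1-one; 6 S-ethyl (2E)-4,4-dimethyl-5-oxopent-2-enethioate
Product: 9 S-ethyl 2-[(1S,3S,6S)-3-hydroxy-2,2,6-trimethyl-6-propanoylcyclohexyl]ethanethioate (racemate), via γ-samario samarium enolate 7 (not isolated), via samarium alkoxide enolate 8 (not isolated)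
Conditions: SmI2 (2.3 equiv), HMPA (10 equiv), THF, rt, slow addition of 2; then 6 (0.9 equiv), −78 to 0 °C, high dilution; aq NH4Cl
Reagents that add atoms: none
Why: Proposed new method: single-electron transfer from SmI2 to 2 gives a ketyl whose cyclopropane bond breaks (cyclopropylcarbinyl fragmentation; the two ring CH2 groups are equivalent) to an enolate of trivalent samarium with a primary radical at C2, which a second SmI2 reduces to the alkylsamarium, so that 7 is a 1,3-bis-nucleophile at C2 and C10. When 6 is added, the alkylsamarium adds to the aldehyde (C2–C3) and the enolate of 8 then closes ring A by 6-exo-trig Michael addition to the enethioate (C5–C10). The closest known reaction types are the SmI2/HMPA reductive ring opening of cyclopropyl ketones with trapping of the samarium enolate, the two-stage samarium Barbier (samarium Grignard) addition of alkylsamariums to aldehydes, and the intramolecular Michael addition of samarium enolates; using a γ-samario enolate as a [3+3] partner is the new element. C3 is formed first and without facial control, so 9 is racemic (resolved in step 5). C5 and C10 are set relative to C3 in a chair-like transition state with the C3–O–Sm group and the acceptor arm on C5 equatorial, while allylic 1,3-strain in the tetrasubstituted enolate turns the C1–C2 bond toward the methyl group, which leaves the C10 methyl axial and the propanoyl group equatorial (the trans relation of C10–CH3 and C5–H in the target). The alkylsamarium must choose the aldehyde over the thioester and over unreacted 2, and the enolate must choose the internal acceptor: slow addition of 2 keeps it scarce, the α-quaternary aldehyde is the most electrophilic site and cannot be enolised, and the six-membered closure outruns intermolecular reactions at high dilution.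

Step 5
Reactants: 9 S-ethyl 2-[(1S,3S,6S)-3-hydroxy-2,2,6-trimethyl-6-propanoylcyclohexyl]ethanethioate (racemate)
Product: 10 S-ethyl 2-[(1S,3S,6S)-2,2,6-trimethyl-6-propanoyl-3-{[(1S,4R)-4,7,7-trimethyl-3-oxo-2-oxabicyclo[2.2.1]heptane-1-carbonyl]oxy}cyclohexyl]ethanethioate
Conditions: (1S)-(−)-camphanic chloride, Et3N, DMAP (cat.), CH2Cl2, rt; separation of the two diastereomers (chromatography or crystallisation)
Reagents that add atoms: (1S,4R)-camphanoyl chloride, ClC(=O)[C@@]12CC[C@@](C)(C(=O)O1)C2(C)C
Why: Acylation with an enantiopure acid chloride gives two diastereomeric camphanates that are separated (classical resolution through covalent diastereomers); the (1S,3S,6S) ester is kept, which fixes the absolute configuration of C3, C5 and C10, and the camphanate protects O3 until step 17.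

Step 6
Reactants: 10 camphanate thioester (name as in step 5)
Product: 11 (1S,3S,4S)-2,2,4-trimethyl-3-(2-oxoethyl)-4-propanoylcyclohexyl (1S,4R)-4,7,7-trimethyl-3-oxo-2-oxabicyclo[2.2.1]heptane-1-carboxylate
Conditions: Et3SiH, Pd/C (10 %), acetone, rt
Reagents that add atoms: none
Why: Fukuyama reduction: palladium-mediated reduction of the thioester by the silane stops at the aldehyde and leaves the ketone, the ester and the lactone untouched.

Step 7
Reactants: 11 keto aldehyde (name as in step 6)
Product: 12 (2S,4aS,8aS)-1,1,4a,6-tetramethyl-5-oxo-1,2,3,4,4a,5,8,8a-octahydronaphthalen-2-yl (1S,4R)-4,7,7-trimethyl-3-oxo-2-oxabicyclo[2.2.1]heptane-1-carboxylate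
Conditions: p-TsOH·H2O (cat.), toluene, 80 °C, molecular sieves
Reagents that add atoms: none
Why: Acid-catalysed intramolecular aldol condensation of a 1,5-keto aldehyde (Robinson-type ring closure): only the ethyl CH2 (C8) can reach the aldehyde C7 through a six-membered transition state, which closes ring B as the 8-methyl-7-en-9-one, while C5 and C10 cannot enolise and keep their configuration.

Step 8
Reactants: 12 enone camphanate (name as in step 7)
Product: 13 (2S,4aS,8aS)-1,1,4a,6-tetramethyl-5-[(trifluoromethanesulfonyl)oxy]-1,2,3,4,4a,8a-hexahydronaphthalen-2-yl (1S,4R)-4,7,7-trimethyl-3-oxo-2-oxabicyclo[2.2.1]heptane-1-carboxylate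
Conditions: KN(SiMe3)2 (1.2 equiv), THF, −78 °C; PhNTf2, −78 to 0 °C
Reagents that add atoms: N-phenylbis(trifluoromethanesulfonimide), FC(F)(F)S(=O)(=O)N(c1ccccc1)S(=O)(=O)C(F)(F)F
Why: Enol triflate formation from an extended enolate: the enone has no α′-hydrogen (C10 is quaternary), so the base removes a γ-hydrogen at C6 and O-triflation of the linear dienolate gives the 6,8-dien-9-yl triflate, which already holds the ring B diene of the target.

Step 9
Reactants: 14 (2E,6E)-farnesol
Product: 15 (2E,6E)-farnesyl acetate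
Conditions: Ac2O, pyridine, DMAP (cat.), CH2Cl2, rt
Reagents that add atoms: acetic anhydride, CC(=O)OC(C)=O
Why: Acetylation; the allylic acetate deactivates the 2,3-alkene toward the electrophilic oxidant of the next step.

Step 10
Reactants: 15 (2E,6E)-farnesyl acetate
Product: 16 (2E,6S,7S,10S)-6,7:10,11-diepoxy-3,7,11-trimethyldodec-2-en-1-yl acetate
Conditions: L-fructose-derived Shi ketone (30 mol %), Oxone (2KHSO5·KHSO4·K2SO4), K2CO3, Bu4NHSO4, MeCN/CH2(OMe)2/aq borate buffer (pH 10.5), 0 °C
Reagents that add atoms: potassium peroxymonosulfate (active part of Oxone), [K+].[O-]S(=O)(=O)OO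
Why: Shi asymmetric epoxidation (chiral dioxirane): the two electron-rich trisubstituted alkenes react, the 2,3-alkene next to the acetate does not, and the L-fructose-derived ketone gives the (6S,7S,10S) bis-epoxide by reagent control.

Step 11
Reactants: 16 bis-epoxide (name as in step 10)
Product: 18 [(3S,5aS,6R,9aS)-3-hydroxy-2,2,5a-trimethyl-7-methylidenedecahydro-1-benzoxepin-6-yl]methyl acetate, via trimethylsilyl ether 17 (not isolated)
Conditions: Me3SiOSO2CF3 (1.2 equiv), 2,6-di-tert-butyl-4-methylpyridine, CH2Cl2, −78 °C; then citric acid, MeOH, rt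
Reagents that add atoms: none
Why: Lewis acid-promoted tandem oxa-/carbacyclisation of a 1,5-diepoxide terminated by an alkene (epoxonium cascade): the 6,7-epoxide oxygen opens the silyl-activated terminal epoxide at its tertiary carbon (oxepane), the 2,3-alkene opens the resulting epoxonium at C7 with inversion through a chair transition state (cyclohexane), and proton loss gives the exocyclic alkene, so that C9a and C3 keep the epoxide configurations, C5a is set by the anti opening and C6 by the E-alkene (CH2OAc equatorial).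

Step 12
Reactants: 18 bicyclic alkene (name as in step 11)
Product: 19 [(3S,5aS,6R,7R,9aS)-3-hydroxy-2,2,5a,7-tetramethyldecahydro-1-benzoxepin-6-yl]methyl acetate
Conditions: H2 (1 atm), Pd/C (10 %), EtOAc, rt
Reagents that add atoms: none
Why: Heterogeneous catalytic hydrogenation from the face opposite the axial C5a methyl puts the new hydrogen on C7 from the equatorial side and leaves the C7 methyl axial, cis to the C5a methyl as in the target.

Step 13
Reactants: 19 hydroxy acetate (name as in step 12)
Product: 20 (3S,5aS,6R,7R,9aS)-6-(hydroxymethyl)-2,2,5a,7-tetramethyldecahydro-1-benzoxepin-3-ol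
Conditions: K2CO3 (cat.), MeOH, rt
Reagents that add atoms: none
Why: Base-catalysed transesterification (methanolysis) removes the acetate without touching a stereocenter.

Step 14
Reactants: 20 diol (name as in step 13)
Product: 21 (5aS,6R,7R,9aS)-2,2,5a,7-tetramethyl-3-oxodecahydro-1-benzoxepine-6-carbaldehyde
Conditions: Dess–Martin periodinane (2.6 equiv), NaHCO3, CH2Cl2, rt
Reagents that add atoms: none
Why: Dess–Martin oxidation of both alcohols gives the oxepanone (the C3 stereocenter is erased) and the aldehyde under buffered conditions that do not epimerise C6.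

Step 15
Reactants: 21 keto aldehyde (name as in step 14)
Product: 22 (5aS,6R,7R,9aS)-6-ethenyl-2,2,5a,7-tetramethyloctahydro-1-benzoxepin-3(2H)-one
Conditions: Ph3PCH3Br (1.3 equiv), KN(SiMe3)2 (1.2 equiv), THF, 0 °C; then 21, −78 to 0 °C
Reagents that add atoms: methyltriphenylphosphonium bromide, C[P+](c1ccccc1)(c1ccccc1)c1ccccc1.[Br-]
Why: Wittig methylenation: the non-stabilised ylide reacts with the aldehyde at low temperature much faster than with the hindered α,α-disubstituted ketone, and fast addition avoids epimerisation at C6.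

Step 16
Reactants: 22 vinyl ketone (name as in step 15); 13 dienyl triflate (name as in step 8)
Product: 24 (2S,4aS,8aR)-1,1,4a,6-tetramethyl-5-{2-[(5aS,6R,7R,9aS)-2,2,5a,7-tetramethyl-3-oxodecahydro-1-benzoxepin-6-yl]ethyl}-1,2,3,4,4a,8a-hexahydronaphthalen-2-yl (1S,4R)-4,7,7-trimethyl-3-oxo-2-oxabicyclo[2.2.1]heptane-1-carboxylate, via B-alkyl-9-borabicyclononane 23 (not isolated)
Conditions: 9-BBN (1.3 equiv), THF, 0 °C to rt; then 13, Pd(dppf)Cl2 (10 mol %), AsPh3, K3PO4 (3 M aq), DMF, 45 °C
Reagents that add atoms: none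
Why: B-alkyl Suzuki–Miyaura coupling: anti-Markovnikov hydroboration of the vinyl group by 9-BBN (the hindered ketone reacts far more slowly) and palladium-catalysed coupling of the primary alkylborane with the dienyl triflate forms C9–C11 and keeps the diene in place.

Step 17
Reactants: 24 coupled camphanate (name as in step 16)
Product: 25 (5aS,6R,7R,9aS)-6-{2-[(4aR,6S,8aS)-6-hydroxy-2,5,5,8a-tetramethyl-4a,5,6,7,8,8a-hexahydronaphthalen-1-yl]ethyl}-2,2,5a,7-tetramethyloctahydro-1-benzoxepin-3(2H)-one (CNP0106412.1)
Conditions: K2CO3 (cat.), MeOH/THF, 45 °C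
Reagents that add atoms: none
Why: Carbonate-catalysed methanolysis (transesterification) removes the camphanate and frees the 3-hydroxyl; no stereocenter and neither the diene nor the oxepanone is touched.

**Compound list**

1 | 1-methylcyclopropane-1-carboxylic acid | CC1(CC1)C(=O)O | starting material
2 | 1-(1-methylcyclopropyl)propan-1-one | CCC(=O)C1(C)CC1 | intermediate
3 | 3-hydroxy-2,2-dimethylpropanal | CC(C)(CO)C=O | starting material
4 | S-ethyl 2-(triphenyl-λ5-phosphanylidene)ethanethioate | CCSC(=O)C=P(c1ccccc1)(c1ccccc1)c1ccccc1 | intermediate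
5 | S-ethyl (2E)-5-hydroxy-4,4-dimethylpent-2-enethioate | CCSC(=O)/C=C/C(C)(C)CO | intermediate
6 | S-ethyl (2E)-4,4-dimethyl-5-oxopent-2-enethioate | CCSC(=O)/C=C/C(C)(C)C=O | intermediate
7 | diiodo{3-methyl-4-[(diiodosamario)oxy]hex-3-en-1-yl}samarium | CCC(O[Sm](I)I)=C(C)CC[Sm](I)I | intermediate
8 | S-ethyl (2E)-5,9-bis[(diiodosamario)oxy]-4,4,8-trimethylundeca-2,8-dienethioate | CCC(O[Sm](I)I)=C(C)CCC(O[Sm](I)I)C(C)(C)/C=C/C(=O)SCC | intermediate
9 | S-ethyl 2-[(1S,3S,6S)-3-hydroxy-2,2,6-trimethyl-6-propanoylcyclohexyl]ethanethioate (racemate; enantiomer carried on is shown) | CCC(=O)[C@@]1(C)CC[C@H](O)C(C)(C)[C@@H]1CC(=O)SCC | intermediate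
10 | S-ethyl 2-[(1S,3S,6S)-2,2,6-trimethyl-6-propanoyl-3-{[(1S,4R)-4,7,7-trimethyl-3-oxo-2-oxabicyclo[2.2.1]heptane-1-carbonyl]oxy}cyclohexyl]ethanethioate | CCC(=O)[C@@]1(C)CC[C@H](OC(=O)[C@@]23CC[C@@](C)(C(=O)O2)C3(C)C)C(C)(C)[C@@H]1CC(=O)SCC | intermediate
11 | (1S,3S,4S)-2,2,4-trimethyl-3-(2-oxoethyl)-4-propanoylcyclohexyl (1S,4R)-4,7,7-trimethyl-3-oxo-2-oxabicyclo[2.2.1]heptane-1-carboxylate | CCC(=O)[C@@]1(C)CC[C@H](OC(=O)[C@@]23CC[C@@](C)(C(=O)O2)C3(C)C)C(C)(C)[C@@H]1CC=O | intermediate
12 | (2S,4aS,8aS)-1,1,4a,6-tetramethyl-5-oxo-1,2,3,4,4a,5,8,8a-octahydronaphthalen-2-yl (1S,4R)-4,7,7-trimethyl-3-oxo-2-oxabicyclo[2.2.1]heptane-1-carboxylate | O=C1C(C)=CC[C@H]2C(C)(C)[C@@H](OC(=O)[C@@]34CC[C@@](C)(C(=O)O3)C4(C)C)CC[C@]12C | intermediate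
13 | (2S,4aS,8aS)-1,1,4a,6-tetramethyl-5-[(trifluoromethanesulfonyl)oxy]-1,2,3,4,4a,8a-hexahydronaphthalen-2-yl (1S,4R)-4,7,7-trimethyl-3-oxo-2-oxabicyclo[2.2.1]heptane-1-carboxylate | CC1=C(OS(=O)(=O)C(F)(F)F)[C@@]2(C)CC[C@H](OC(=O)[C@@]34CC[C@@](C)(C(=O)O3)C4(C)C)C(C)(C)[C@@H]2C=C1 | intermediate
14 | (2E,6E)-3,7,11-trimethyldodeca-2,6,10-trien-1-ol (farnesol) | CC(C)=CCC/C(C)=C/CC/C(C)=C/CO | starting material
15 | (2E,6E)-3,7,11-trimethyldodeca-2,6,10-trien-1-yl acetate | CC(C)=CCC/C(C)=C/CC/C(C)=C/COC(C)=O | intermediate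
16 | (2E,6S,7S,10S)-6,7:10,11-diepoxy-3,7,11-trimethyldodec-2-en-1-yl acetate | CC(=O)OC/C=C(C)/CC[C@@H]1O[C@@]1(C)CC[C@@H]1OC1(C)C | intermediate
17 | [(3S,5aS,6R,9aS)-2,2,5a-trimethyl-7-methylidene-3-[(trimethylsilyl)oxy]decahydro-1-benzoxepin-6-yl]methyl acetate | CC(=O)OC[C@@H]1C(=C)CC[C@@H]2OC(C)(C)[C@@H](O[Si](C)(C)C)CC[C@]21C | intermediate
18 | [(3S,5aS,6R,9aS)-3-hydroxy-2,2,5a-trimethyl-7-methylidenedecahydro-1-benzoxepin-6-yl]methyl acetate | CC(=O)OC[C@@H]1C(=C)CC[C@@H]2OC(C)(C)[C@@H](O)CC[C@]21C | intermediate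
19 | [(3S,5aS,6R,7R,9aS)-3-hydroxy-2,2,5a,7-tetramethyldecahydro-1-benzoxepin-6-yl]methyl acetate | CC(=O)OC[C@@H]1[C@H](C)CC[C@@H]2OC(C)(C)[C@@H](O)CC[C@]21C | intermediate
20 | (3S,5aS,6R,7R,9aS)-6-(hydroxymethyl)-2,2,5a,7-tetramethyldecahydro-1-benzoxepin-3-ol | OC[C@@H]1[C@H](C)CC[C@@H]2OC(C)(C)[C@@H](O)CC[C@]21C | intermediate
21 | (5aS,6R,7R,9aS)-2,2,5a,7-tetramethyl-3-oxodecahydro-1-benzoxepine-6-carbaldehyde | O=C[C@@H]1[C@H](C)CC[C@@H]2OC(C)(C)C(=O)CC[C@]21C | intermediate
22 | (5aS,6R,7R,9aS)-6-ethenyl-2,2,5a,7-tetramethyloctahydro-1-benzoxepin-3(2H)-one | C=C[C@@H]1[C@H](C)CC[C@@H]2OC(C)(C)C(=O)CC[C@]21C | intermediate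
23 | 9-{2-[(5aS,6R,7R,9aS)-2,2,5a,7-tetramethyl-3-oxodecahydro-1-benzoxepin-6-yl]ethyl}-9-borabicyclo[3.3.1]nonane | C1CCC2CCCC1B2CC[C@@H]1[C@H](C)CC[C@@H]2OC(C)(C)C(=O)CC[C@]21C | intermediate
24 | (2S,4aS,8aR)-1,1,4a,6-tetramethyl-5-{2-[(5aS,6R,7R,9aS)-2,2,5a,7-tetramethyl-3-oxodecahydro-1-benzoxepin-6-yl]ethyl}-1,2,3,4,4a,8a-hexahydronaphthalen-2-yl (1S,4R)-4,7,7-trimethyl-3-oxo-2-oxabicyclo[2.2.1]heptane-1-carboxylate | CC1=C(CC[C@@H]2[C@H](C)CC[C@@H]3OC(C)(C)C(=O)CC[C@]32C)[C@@]2(C)CC[C@H](OC(=O)[C@@]45CC[C@@](C)(C(=O)O4)C5(C)C)C(C)(C)[C@@H]2C=C1 | intermediate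
25 | (5aS,6R,7R,9aS)-6-{2-[(4aR,6S,8aS)-6-hydroxy-2,5,5,8a-tetramethyl-4a,5,6,7,8,8a-hexahydronaphthalen-1-yl]ethyl}-2,2,5a,7-tetramethyloctahydro-1-benzoxepin-3(2H)-one (CNP0106412.1) | CC1=C(CC[C@@H]2[C@H](C)CC[C@@H]3OC(C)(C)C(=O)CC[C@]32C)[C@@]2(C)CC[C@H](O)C(C)(C)[C@@H]2C=C1 | target

**Totals and risks**

Total step count: 17 (steps 1–8 right half, steps 9–15 left half, steps 16–17 union and deprotection).
Longest linear sequence: 9 steps (steps 2, 3, 4, 5, 6, 7, 8, 16, 17; the left-half line, steps 9–17, is equally long).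

Most likely to fail:

Step 4 (Proposed new method). What may go wrong: the alkylsamarium end of 7 is quenched before it meets 6 (protonation by the α-CH2 of unreacted 2, or addition to 2), or the samarium enolate fails to close ring A and is only protonated. The fallback uses known chemistry, sets out from 2 and 6, and comes back at 9. Homo-conjugate ring opening of 2 with Me3SiI and aqueous work-up gives 6-iodo-4-methylhexan-3-one F1. Iodine–zinc exchange (Et2Zn, CuI cat., 50 °C) gives bis(3-methyl-4-oxohexyl)zinc F2. Addition of F2 to aldehyde 6, catalysed by Ti(OiPr)4 and (1R,2R)-N,N′-(cyclohexane-1,2-diyl)bis(trifluoromethanesulfonamide) in toluene at −20 °C, gives S-ethyl (2E,5S)-5-hydroxy-4,4,8-trimethyl-9-oxoundec-2-enethioate F3 with reagent control at C3. KOC(CH3)3 in THF/t-BuOH at 0 °C then closes ring A by 6-exo Michael addition through the more substituted (thermodynamic) enolate. This gives 9 as the (1S,3S,6S) enantiomer, so step 5 becomes a plain acylation.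

Step 11. What may go wrong: exo-mode opening of the epoxonium ion, or proton loss before the C–C bond forms, because the allylic acetate lowers the nucleophilicity of the terminating alkene. The fallback sets out from 16 and comes back at 18 by making the two rings in separate operations. Cp2TiCl (from Cp2TiCl2 and Mn dust, with collidine hydrochloride and Me3SiCl for turnover) opens both epoxides homolytically. The tertiary ring radical closes the cyclohexane by 6-endo addition to the 2,3-alkene and ends as the exocyclic alkene, and the side-chain radical ends as the allylic alcohol. This gives [(1R,2S,3S)-3-hydroxy-2-[(3S)-3-hydroxy-4-methylpent-4-en-1-yl]-2-methyl-6-methylidenecyclohexyl]methyl acetate F4. The oxepane is then closed by Markovnikov alkoxymercuration of the isopropenyl group by the ring hydroxyl (Hg(OCOCF3)2, CH2Cl2, −20 °C) via the organomercurial [(3S,5aS,6R,9aS)-3-hydroxy-2,5a-dimethyl-7-methylidene-2-{[(trifluoroacetoxy)mercurio]methyl}decahydro-1-benzoxepin-6-yl]methyl acetate F5, and NaBH4/NaOH demercuration gives 18. A residual weakness is that the exocyclic alkene of F4 can also be mercurated; one equivalent of the mercury salt at low temperature is used to favour the intramolecular capture.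

Step 16. What may go wrong: slow oxidative addition and transmetalation at the tetrasubstituted C9 triflate next to the quaternary C10, with hydrolysis of the triflate or partial reduction of the oxepanone by the borane taking over. The fallback sets out from 22 (through 23) and 13 and comes back at 24. Iodinolysis of the alkylborane 23 (I2, NaOMe, MeOH, 0 °C) gives (5aS,6R,7R,9aS)-6-(2-iodoethyl)-2,2,5a,7-tetramethyloctahydro-1-benzoxepin-3(2H)-one F6. Nickel-catalysed reductive cross-electrophile coupling of F6 with triflate 13 (NiCl2(dme), 4,4′-di-tert-butyl-2,2′-bipyridine, Zn dust, DMA, rt) then forms the C9–C11 bond without a preformed organometallic reagent.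

Further compounds
F1 | step 4 | 6-iodo-4-methylhexan-3-one | CCC(=O)C(C)CCI
F2 | step 4 | bis(3-methyl-4-oxohexyl)zinc | CCC(=O)C(C)CC[Zn]CCC(C)C(=O)CC
F3 | step 4 | S-ethyl (2E,5S)-5-hydroxy-4,4,8-trimethyl-9-oxoundec-2-enethioate | CCC(=O)C(C)CC[C@H](O)C(C)(C)/C=C/C(=O)SCC
F4 | step 11 | [(1R,2S,3S)-3-hydroxy-2-[(3S)-3-hydroxy-4-methylpent-4-en-1-yl]-2-methyl-6-methylidenecyclohexyl]methyl acetate | CC(=O)OC[C@@H]1C(=C)CC[C@H](O)[C@@]1(C)CC[C@H](O)C(C)=C
F5 | step 11 | [(3S,5aS,6R,9aS)-3-hydroxy-2,5a-dimethyl-7-methylidene-2-{[(trifluoroacetoxy)mercurio]methyl}decahydro-1-benzoxepin-6-yl]methyl acetate | CC(=O)OC[C@@H]1C(=C)CC[C@@H]2OC(C)(C[Hg]OC(=O)C(F)(F)F)[C@@H](O)CC[C@]21C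
F6 | step 16 | (5aS,6R,7R,9aS)-6-(2-iodoethyl)-2,2,5a,7-tetramethyloctahydro-1-benzoxepin-3(2H)-one | ICC[C@@H]1[C@H](C)CC[C@@H]2OC(C)(C)C(=O)CC[C@]21C
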